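## The problem

The target (17) is a pentabrominated diaryl ether. Ring A is a hydroquinone with hydroxyls at C2 and C5, the aryloxy bridge at C1, bromine at C4 and C6 and hydrogen at C3. Ring B is a 4-hydroxyphenyl ring (bridge at C1', hydroxyl at C4') with bromine at C3', C5' and C6' and hydrogen at C2'. There is no stereocentre, so the whole task is regiochemistry on two electron-rich rings.

Four bromines (C4, C6, C3', C5') lie ortho to a hydroxyl and could be placed by phenol-directed bromination. The C6' bromine is ortho only to the bridging oxygen and meta to the hydroxyl, so ring B has to arrive with it in place. On ring A, C3 must stay free although it is ortho to the C2 hydroxyl. The C2 oxygen must therefore be masked and the C5 oxygen free when ring A is brominated, and the C1 oxygen must be a third, different one.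

Once aryl bromides are present, organolithium reagents, dissolving metals and hydrogenolysis are excluded. The free bromohydroquinone is easily oxidised to the quinone and should be released last.

The feature that allows a benzannulation is C5. It bears a hydroxyl and is flanked by C4 and C6, which each need only a group replaceable by bromine. C5 can therefore be a carbonyl ligand inserted between an alkyne carbon (C4) and an alkene terminus (C6), with C2 and its oxygen from an alkoxycarbene carbon and C1 with its aryloxy group from the adjacent alkene carbon.

## Retrosynthesis

**17 to 16.** The two O–CH3 bonds (at C2 of ring A and C4' of ring B) are cut last. This keeps the oxidisable hydroquinone masked as the monophenol 16 until the end. Methyl is chosen because one methyl comes directly from the carbene alkoxy group and the other survives every earlier step; benzyl would call for hydrogenolysis, which the bromines forbid. The forward step must cleave a methoxy group flanked by two bromines without touching the diaryl ether.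

**16 to 15.** The C4–Br and C6–Br bonds are cut. Both carbons are ortho to the free C5 hydroxyl of 15, while the C2 oxygen is still a methyl ether, so C3 is not activated by a free hydroxyl. Silicon at C4 is a placeholder that leaves by ipso substitution. Ring B already carries its three bromines and is deactivated. The forward step needs two equivalents of electrophilic bromine to react on ring A only, without oxidation to the quinone.

**15 to 12 and 13.** The C2–C3, C4–C5 and C5–C6 bonds are cut together, so ring A falls apart into the zerovalent chromium carbene complex 12, the alkyne 13 and one carbonyl ligand of 12. Cutting the diaryl ether instead would mean coupling two ortho-substituted partners and making a ring A piece with three differentiated oxygens separately. Here the three oxygens arrive differentiated by construction: methoxy at C2, free hydroxyl at C5, aryloxy at C1. The forward reaction must orient the alkyne with silicon next to C5 and must tolerate the α-aryloxy group and three C–Br bonds.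

**12 to 8 and 9.** The chromium–carbon bond and the O–CH3 bond of the carbene are cut, giving the acid chloride 8 and Cr(CO)6 (9). The usual organolithium entry to such complexes would exchange the aryl bromines, so the polarity is reversed: a nucleophilic chromate is acylated. The forward step requires acylation to be faster than electron transfer to the C–Br bonds.

**8 to 4 and 5.** The acid chloride comes from acid 7 and ester 6, and in 6 the vinyl C–O bond is cut to give phenol 4 and the three-carbon ester 5. Cutting on the aryl side of that oxygen would need a substitution on a tribrominated ring. The forward step must leave the phenoxide on C2 of the acrylate, not on C3.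

**4 to 3 to 1.** The bromine ortho to the phenol oxygen of 4 (C6' of the target) is cut first. At this stage it is ortho to a free hydroxyl, so the bromine that no later hydroxyl could direct is easy to place. Phenol 3 is then traced to 1 by cutting the C–O bond at the one ring position of 1 with no ortho substituent. The forward steps must oxidise that C–H bond only and stop at monobromination.

## Roads not taken

**Alternative 1:** The cut is on the ring B side of the ether (C1'–O) together with the C6'–Br bond. The magnesium phenoxide of 2,4-dibromo-3,6-dimethoxyphenol A2 would add to 3,5-dibromo-4-methoxybenzyne A3, generated from the iodo triflate A4 by iodine–magnesium exchange and loss of triflate. The arylmagnesium left at C6' would be quenched with an electrophilic bromine source, giving the tri-O-methyl ether A1, one demethylation from 17.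
- Merits: it is convergent and makes the ether and the hardest bromine in one step. A2 should be one bromination from 2,5-dimethoxyphenol and A4 two steps from 3, so about six steps in all, clearly shorter than the chosen nine. Addition away from the bromine next to the aryne, leaving the carbanion beside that bromine, gives the right regiochemistry.
- Weak points: the oxygen of A2 is flanked by bromine and methoxy and is a poor nucleophile toward a short-lived aryne. The arylmagnesium formed has an ortho bromine and can expel magnesium bromide to give a second aryne. Three-component aryne trapping is much less established for phenoxides than for thiolates or amides.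
- Comparison: in step count and convergence this road is better. The chosen plan sets against it that each of its bond-forming steps belongs to a reaction class with direct precedent, and that the substitution pattern of ring A follows from the connectivity of the benzannulation, not from competition between two aryne carbons. The price is stoichiometric chromium and three more steps.

**Alternative 2:** The cut is in ring B (C1'–C6' and C4'–C5'), with ring A arriving complete as the furyl ether A6. A [4+2] cycloaddition of A6 with methyl propiolate and opening of the oxabicycle at its acetal carbon would give the phenol A5, with an ester at C6'.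
- Merits: the para relation of the two ring B oxygens arises automatically, no metal is needed, and the new hydroxyl then directs bromine to C3' and C5'.
- Weak points: the ester at C6' has to be exchanged for bromine by hydrolysis and decarboxylative bromination, the least reliable way to place the hardest bromine. 2-Aryloxyfurans are acid-labile and not trivial to make from a hindered phenol such as A2. The step count is no lower than in the chosen plan.
- Comparison: this road avoids chromium and low-valent metals, which is a real advantage. The chosen plan places the C6' bromine by a simple phenol bromination (step 2) and needs no functional group exchange on ring B.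

**Alternative 3:** The cut is the C4–C5 bond of ring A, formed when the racemic 4-vinylcyclobutenone A8 opens on heating to a dienylketene and closes to the phenol A7. A7 differs from 15 only by hydrogen in place of silicon and would reach 16 by the same bromination.
- Merits: it is thermal and metal-free, and the bromines never meet a reducing metal. That is a genuine advantage over step 6 of the chosen plan.
- Weak points: A8 needs a semisquaric acid derivative carrying the aryloxy group, addition of a vinyl metal to one carbonyl without displacement of the vinylogous aryl ester, and O-methylation of a tertiary alkoxide. That is at least four steps of squarate chemistry, each with its own selectivity question.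
- Comparison: both routes pass through the same kind of dienylketene. The chosen one assembles it in one operation from three simple pieces and takes C5 from a carbonyl ligand, whereas the Moore route is probably kinder to the bromines but longer up to the ring-closure substrate.

Key step: step 7

## Route

Remark: 5 is used as the racemate. In the SMILES of 14 the Cr(CO)3 unit is written as a separate fragment because the η6 bond to ring A cannot be expressed.

Step 1
Reactants: 1 2,6-dibromoanisole (1,3-dibromo-2-methoxybenzene)
Product: 3 3,5-dibromo-4-methoxyphenol, via arylboronic pinacol ester 2 (not isolated)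
Conditions: B2pin2 (1.0 equiv), [Ir(OMe)(cod)]2 (1.5 mol %), 4,4'-di-tert-butyl-2,2'-bipyridine (3 mol %), THF, 80 °C; evaporate; then KHSO5 (as Oxone), acetone/H2O, rt
Reagents that add atoms: bis(pinacolato)diboron, CC1(C)OB(OC1(C)C)B1OC(C)(C)C(C)(C)O1 (boron and pinacolate of intermediate 2 only); potassium peroxymonosulfate, [K+].OOS(=O)(=O)[O-] (hydroxyl oxygen of 3)
Why: Iridium-catalysed C–H borylation is sterically governed and should take the only C–H bond with no ortho substituent (para to methoxy, meta to both bromines), with the C–Br bonds untouched; oxidation of the C–B bond in the same pot gives the phenol (one-pot borylation/oxidation route to meta-substituted phenols).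

Step 2
Reactants: 3 3,5-dibromo-4-methoxyphenol
Product: 4 2,3,5-tribromo-4-methoxyphenol
Conditions: Br2 (1.0 equiv), CH2Cl2/AcOH, 0 °C
Reagents that add atoms: bromine, BrBr
Why: Electrophilic aromatic bromination directed by the free hydroxyl; para is blocked by methoxy, the two ortho positions are equivalent, and under non-basic conditions the first bromine deactivates the ring enough for one equivalent to stop at the monobromide.

Step 3
Reactants: 4 2,3,5-tribromo-4-methoxyphenol; 5 methyl 2,3-dibromopropanoate (racemic)
Product: 6 methyl 2-(2,3,5-tribromo-4-methoxyphenoxy)prop-2-enoate
Conditions: K2CO3 (3 equiv), acetone, reflux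
Reagents that add atoms: none
Why: Known conversion of phenols into 2-aryloxyacrylates with 2,3-dibromopropanoates and carbonate: 5 loses HBr to methyl 2-bromoacrylate in the flask, and an addition–substitution–elimination sequence leaves the aryloxy group on C2 with net loss of two HBr.

Step 4
Reactants: 6 methyl 2-(2,3,5-tribromo-4-methoxyphenoxy)prop-2-enoate
Product: 7 2-(2,3,5-tribromo-4-methoxyphenoxy)prop-2-enoic acid
Conditions: LiOH·H2O, THF/H2O, 0 °C to rt; then 1 M HCl
Reagents that add atoms: lithium hydroxide (aqueous), [Li+].[OH-]
Why: Ester saponification; the α-aryloxy group lowers the electrophilicity of the β-carbon, so hydroxide should attack the ester carbonyl and not add in conjugate fashion.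

Step 5
Reactants: 7 2-(2,3,5-tribromo-4-methoxyphenoxy)prop-2-enoic acid
Product: 8 2-(2,3,5-tribromo-4-methoxyphenoxy)prop-2-enoyl chloride
Conditions: (COCl)2, DMF (cat.), CH2Cl2, 0 °C to rt; concentrate, use crude at once
Reagents that add atoms: oxalyl chloride, O=C(Cl)C(Cl)=O
Why: Acid chloride formation through the Vilsmeier-type chloroiminium catalyst under neutral, cold conditions; the product is used immediately to avoid polymerisation of the captodative acryloyl chloride.

Step 6
Reactants: 8 2-(2,3,5-tribromo-4-methoxyphenoxy)prop-2-enoyl chloride; 9 chromium hexacarbonyl Cr(CO)6
Product: 12 pentacarbonyl{methoxy[1-(2,3,5-tribromo-4-methoxyphenoxy)ethenyl]methylidene}chromium, via disodium pentacarbonylchromate 10 (not isolated), via sodium acylpentacarbonylchromate 11 (not isolated)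
Conditions: Cr(CO)6, NaC10H8 (sodium naphthalenide, 2.0 equiv), THF, −78 °C; add 8, −78 to −20 °C; then Me3OBF4, CH2Cl2, 0 °C
Reagents that add atoms: sodium naphthalenide, [Na+].[CH-]1C=Cc2ccccc2[CH]1 (sodium of intermediates 10 and 11 only); trimethyloxonium tetrafluoroborate, C[O+](C)C.F[B-](F)(F)F
Why: Acylation of the pentacarbonylchromate dianion 10 (chromium in the formal oxidation state minus two) by an acid chloride, then O-methylation of the acylchromate 11 with a hard methylating agent (Semmelhack–Hegedus route to Fischer carbene complexes); it replaces the organolithium route, which the aryl bromines exclude, and acylation at −78 °C is expected to outrun electron transfer to the C–Br bonds.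

Step 7
Reactants: 12 pentacarbonyl{methoxy[1-(2,3,5-tribromo-4-methoxyphenoxy)ethenyl]methylidene}chromium; 13 trimethylsilylacetylene
Product: 15 4-methoxy-5-(2,3,5-tribromo-4-methoxyphenoxy)-2-(trimethylsilyl)phenol, via tricarbonylchromium arene complex 14 (not isolated)
Conditions: 13 (2 equiv), THF (0.05 M), 50 °C, sealed tube, Ar; then air, rt
Reagents that add atoms: none
Why: Thermal loss of one carbonyl ligand from 12 lets 13 bind and insert into the chromium–carbene bond, giving a vinylcarbene; a carbonyl ligand then migrates onto it to give a chromium-bound dienylketene. The ketene carbon bonds to the CH2 terminus of the aryloxyvinyl group in a 6π electrocyclization and the cyclohexadienone tautomerises to the phenol, which stays on Cr(CO)3 as 14 until air releases it. This is the Dötz benzannulation of alkenyl(methoxy)carbene pentacarbonylchromium complexes with terminal alkynes, known for silylacetylenes and for α-alkoxyalkenyl complexes derived from cyclic enol ethers; the α-aryloxy group is new for the molecule, not for the reaction type. Ring A closes as a six-membered ring by this electrocyclization, with C2–C3, C4–C5 and C5–C6 formed in one operation. No stereocentre is created. The selectivity needed is the orientation of the alkyne: the silyl-bearing carbon must end next to the carbonyl-derived C5 and the CH next to C2, which the steric bias of a terminal alkyne (large group away from the carbene substituents during insertion) should secure. The route does not depend on the fate of silicon: a 1,3-shift to oxygen or loss of the silyl group still leaves C4 and C6 as the two positions ortho to the C5 hydroxyl for step 8. The methoxy group on the carbene carbon and THF as solvent favour carbonyl insertion over five-ring formation.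

Step 8
Reactants: 15 4-methoxy-5-(2,3,5-tribromo-4-methoxyphenoxy)-2-(trimethylsilyl)phenol
Product: 16 2,6-dibromo-4-methoxy-3-(2,3,5-tribromo-4-methoxyphenoxy)phenol
Conditions: Br2 (2.05 equiv), CH2Cl2, −20 to 0 °C
Reagents that add atoms: bromine, BrBr
Why: Electrophilic aromatic bromination at the two positions ortho to the free hydroxyl, by ipso-bromodesilylation at C4 and C–H substitution at C6; C3 is only ortho to a methoxy group on a ring that becomes deactivated, and ring B is deactivated by three bromines.

Step 9
Reactants: 16 2,6-dibromo-4-methoxy-3-(2,3,5-tribromo-4-methoxyphenoxy)phenol
Product: 17 3,5-dibromo-2-(2,3,5-tribromo-4-hydroxyphenoxy)benzene-1,4-diol (target)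
Conditions: BBr3 (6 equiv), CH2Cl2, −78 °C to rt; then H2O
Reagents that add atoms: none
Why: Lewis-acid cleavage of aryl methyl ethers with BBr3 through aryloxyboron bromides and bromomethane; the diaryl ether and the C–Br bonds are inert, and the small reagent should also reach the methoxy group between two bromines on ring B.

## Compound list

1 | 2,6-dibromoanisole (1,3-dibromo-2-methoxybenzene) | COc1c(Br)cccc1Br | starting material
2 | 2-(3,5-dibromo-4-methoxyphenyl)-4,4,5,5-tetramethyl-1,3,2-dioxaborolane | COc1c(Br)cc(cc1Br)B1OC(C)(C)C(C)(C)O1 | intermediate (not isolated)
3 | 3,5-dibromo-4-methoxyphenol | COc1c(Br)cc(O)cc1Br | intermediate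
4 | 2,3,5-tribromo-4-methoxyphenol | COc1c(Br)cc(O)c(Br)c1Br | intermediate
5 | methyl 2,3-dibromopropanoate (racemic) | COC(=O)C(Br)CBr | starting material
6 | methyl 2-(2,3,5-tribromo-4-methoxyphenoxy)prop-2-enoate | COC(=O)C(=C)Oc1cc(Br)c(OC)c(Br)c1Br | intermediate
7 | 2-(2,3,5-tribromo-4-methoxyphenoxy)prop-2-enoic acid | OC(=O)C(=C)Oc1cc(Br)c(OC)c(Br)c1Br | intermediate
8 | 2-(2,3,5-tribromo-4-methoxyphenoxy)prop-2-enoyl chloride | ClC(=O)C(=C)Oc1cc(Br)c(OC)c(Br)c1Br | intermediate
9 | chromium hexacarbonyl Cr(CO)6 | O=C=[Cr](=C=O)(=C=O)(=C=O)(=C=O)=C=O | starting material
10 | disodium pentacarbonylchromate Na2Cr(CO)5 | [Na+].[Na+].O=C=[Cr-2](=C=O)(=C=O)(=C=O)=C=O | intermediate (not isolated)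
11 | sodium pentacarbonyl[2-(2,3,5-tribromo-4-methoxyphenoxy)prop-2-enoyl]chromate | [Na+].C=C(Oc1cc(Br)c(OC)c(Br)c1Br)C(=O)[Cr-](=C=O)(=C=O)(=C=O)(=C=O)=C=O | intermediate (not isolated)
12 | pentacarbonyl{methoxy[1-(2,3,5-tribromo-4-methoxyphenoxy)ethenyl]methylidene}chromium | COC(=[Cr](=C=O)(=C=O)(=C=O)(=C=O)=C=O)C(=C)Oc1cc(Br)c(OC)c(Br)c1Br | intermediate
13 | trimethylsilylacetylene (ethynyltrimethylsilane) | C#C[Si](C)(C)C | starting material
14 | tricarbonyl[η6-4-methoxy-5-(2,3,5-tribromo-4-methoxyphenoxy)-2-(trimethylsilyl)phenol]chromium, metal on ring A | COc1cc([Si](C)(C)C)c(O)cc1Oc1cc(Br)c(OC)c(Br)c1Br.O=C=[Cr](=C=O)=C=O | intermediate (not isolated)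
15 | 4-methoxy-5-(2,3,5-tribromo-4-methoxyphenoxy)-2-(trimethylsilyl)phenol | COc1cc([Si](C)(C)C)c(O)cc1Oc1cc(Br)c(OC)c(Br)c1Br | intermediate
16 | 2,6-dibromo-4-methoxy-3-(2,3,5-tribromo-4-methoxyphenoxy)phenol | COc1cc(Br)c(O)c(Br)c1Oc1cc(Br)c(OC)c(Br)c1Br | intermediate
17 | 3,5-dibromo-2-(2,3,5-tribromo-4-hydroxyphenoxy)benzene-1,4-diol | Oc1cc(Br)c(O)c(Br)c1Oc1cc(Br)c(O)c(Br)c1Br | target

## Step count and least certain steps

Total: 9 steps. Longest linear sequence: 9 steps (1 to 17); 5, 9 and 13 enter as purchased compounds.

**Step 7 (key step).**
- What may go wrong: the chromium-bound dienylketene may be diverted before ring closure. It could stall as a silicon-stabilised ketene, close to a four-membered ring, or cyclise without carbonyl insertion. The captodative carbene complex may also decompose before it takes up the alkyne. Both become more likely if the α-aryloxy oxygen binds chromium or the bulky tribromoaryl group disfavours the s-cis arrangement needed for closure.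
- Fallback (from 4, returning at 16): the chromium route is left and the ether is made by copper. Phenol 4 and commercial (5-formyl-2-methoxyphenyl)boronic acid would be joined by Chan–Lam coupling (Cu(OAc)2, pyridine, 4 Å molecular sieves, CH2Cl2, air) to give 4-methoxy-3-(2,3,5-tribromo-4-methoxyphenoxy)benzaldehyde F1. Baeyer–Villiger oxidation with mCPBA should give 4-methoxy-3-(2,3,5-tribromo-4-methoxyphenoxy)phenyl formate F2; the aryl group here is electron-rich and should migrate. Methanolysis (K2CO3, MeOH) would give 4-methoxy-3-(2,3,5-tribromo-4-methoxyphenoxy)phenol F3, and Br2 (2 equiv) at its two free positions ortho to the hydroxyl leads to 16.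

**Step 6.**
- What may go wrong: electron transfer from the strongly reducing dianion 10 to the tribrominated ring, with loss of bromine, may compete with acylation. Conjugate addition of the soft chromate to the acryloyl chloride is a second way the acylation could fail.
- Fallback (from 4, returning at 16): no other entry to 12 tolerates aryl bromides, so this fallback also leaves chromium, by a metal-free aryl transfer. Commercial 3-iodo-4-methoxybenzaldehyde would be oxidised (mCPBA, TsOH·H2O, MeCN) and captured with 1,3,5-trimethoxybenzene to give (5-formyl-2-methoxyphenyl)(2,4,6-trimethoxyphenyl)iodonium 4-methylbenzenesulfonate F4. With K2CO3 in toluene at 60 °C this should transfer its formylaryl group to the oxygen of 4, giving F1, which continues through F2 and F3 to 16 as described under step 7.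

**Step 3.**
- What may go wrong: substitution by the weakly nucleophilic, ortho-brominated phenoxide may be slow. The 2-bromoacrylate formed in the flask would then polymerise, or the phenoxide would end on C3.
- Fallback (from 4, returning at 6): rhodium-catalysed O–H insertion of 4 with methyl 2-diazo-2-(dimethoxyphosphoryl)acetate (Rh2(OAc)4, toluene, 80 °C) would give methyl 2-(dimethoxyphosphoryl)-2-(2,3,5-tribromo-4-methoxyphenoxy)acetate F5. Horner–Wadsworth–Emmons reaction with aqueous formaldehyde (K2CO3, THF/H2O, rt) installs the methylene group and gives 6.

## Further compounds

F1 | step 7 | 4-methoxy-3-(2,3,5-tribromo-4-methoxyphenoxy)benzaldehyde | COc1ccc(C=O)cc1Oc1cc(Br)c(OC)c(Br)c1Br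
F2 | step 7 | 4-methoxy-3-(2,3,5-tribromo-4-methoxyphenoxy)phenyl formate | COc1ccc(OC=O)cc1Oc1cc(Br)c(OC)c(Br)c1Br
F3 | step 7 | 4-methoxy-3-(2,3,5-tribromo-4-methoxyphenoxy)phenol | COc1ccc(O)cc1Oc1cc(Br)c(OC)c(Br)c1Br
F4 | step 6 | (5-formyl-2-methoxyphenyl)(2,4,6-trimethoxyphenyl)iodonium 4-methylbenzenesulfonate | COc1ccc(C=O)cc1[I+]c1c(OC)cc(OC)cc1OC.Cc1ccc(cc1)S([O-])(=O)=O
F5 | step 3 | methyl 2-(dimethoxyphosphoryl)-2-(2,3,5-tribromo-4-methoxyphenoxy)acetate (racemic) | COC(=O)C(Oc1cc(Br)c(OC)c(Br)c1Br)P(=O)(OC)OC
A1 | alternative 1 | 1,3-dibromo-2,5-dimethoxy-4-(2,3,5-tribromo-4-methoxyphenoxy)benzene (tri-O-methyl ether of the target) | COc1cc(Br)c(OC)c(Br)c1Oc1cc(Br)c(OC)c(Br)c1Br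
A2 | alternative 1 | 2,4-dibromo-3,6-dimethoxyphenol | COc1cc(Br)c(OC)c(Br)c1O
A3 | alternative 1 | 3,5-dibromo-4-methoxybenzyne (3,5-dibromo-4-methoxy-1,2-didehydrobenzene) | COC1=C(Br)C#CC=C1Br
A4 | alternative 1 | 3,5-dibromo-2-iodo-4-methoxyphenyl trifluoromethanesulfonate | COc1c(Br)cc(OS(=O)(=O)C(F)(F)F)c(I)c1Br
A5 | alternative 2 | methyl 2-(2,4-dibromo-3,6-dimethoxyphenoxy)-5-hydroxybenzoate | COC(=O)c1cc(O)ccc1Oc1c(OC)cc(Br)c(OC)c1Br
A6 | alternative 2 | 2-(2,4-dibromo-3,6-dimethoxyphenoxy)furan | COc1cc(Br)c(OC)c(Br)c1Oc1ccco1
A7 | alternative 3 | 4-methoxy-3-(2,3,5-tribromo-4-methoxyphenoxy)phenol | COc1ccc(O)cc1Oc1cc(Br)c(OC)c(Br)c1Br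
A8 | alternative 3 | 4-ethenyl-4-methoxy-3-(2,3,5-tribromo-4-methoxyphenoxy)cyclobut-2-en-1-one (racemic) | COC1(C=C)C(Oc2cc(Br)c(OC)c(Br)c2Br)=CC1=O
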